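D was what I wanted from the next charge, counted in percent of the E charged, and I had to choose that charge among these flasks.

| flask | E | remark | time |
|---|---|---|---|
| Tuesday's | 0.0053 M | run made earlier |  |
| Thursday's | 0.020 M | run made earlier |  |
| Monday's | 0.061 M | run made earlier |  |
| larch | 0.018 M |  | 6.0 d |
| oak | 0.025 M |  | 6.0 d |
| elm | 0.080 M |  | 6.0 d |
| alder | 0.0050 M |  | 6.0 d |
| ash | 0.0060 M |  | 6.0 d |

- Tuesday's (time / d: D / %, E / %): 0.500: 0, 70; 1.67: 4, 45; 2.50: 8, 32; 4.00: 17, 7
- Thursday's (time / d: D / %, E / %): 1.04: 2, 87; 2.00: 2, 84; 3.00: 2, 81; 4.00: 3, 73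
- Monday's (time / d: D / %, E / %): 0.333: 0, 95; 0.833: 0, 98; 1.67: 4, 96; 4.00: 2, 93

(readings scatter by 2 percentage points)

* all flasks from highest to lowest amount of D, in percent of the E charged, at 6.0 d (larch / oak / elm / alder / ash)
* the amount of D, in percent of the E charged of the flask you put first, at 6.0 d
* the amount of D, in percent of the E charged of the flask you put last, at 6.0 d

- solid, in amounts per volume of the solution: E
- at the start none of E is in solution
- what has only dissolved of E counts as not reacted

At 4.00 d, Tuesday's run held 17% of D, Thursday's 3% and Monday's 2%, so the smallest [E] charged had given the best percentage. Percentages hid what stood still, so I turned the loss of E into molar terms. Tuesday's run lost E at 9.54 × 10⁻⁴ M d⁻¹, and Thursday's, from 0.020 M, lost it at 9.46 × 10⁻⁴ M d⁻¹, which I read, within the scatter, as one feed, zero order in the charge. Tuesday's first reading showed an early loss beyond that feed of 0.00111 M.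

I froze both and added them up to 6.0 d. That gave 0.00684 M, which I called the bite: the [E] taken from the solid by that time while solid stands. By this reckoning a charge above the bite keeps, at 6.0 d, the fraction of one minus bite over charge of its E, and a charge below it is reckoned to last less than 6.0 d. Alder and ash lay under the bite, and larch, oak and elm above it. I would have charged alder, at 0.0050 M, the lower charge of those two.

The forecast, reading the runs as “a slow reaction fed by a saturated solution, followed by a slower step to D”, gave alder > ash > larch > oak > elm, with 27% of D first (21% to 36%) and 1.9% last (1.3% to 2.8%).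

The flasks gave alder > ash > larch > oak > elm, with 27.2% in alder and 1.85% in elm.

    Q ⇌ Z (K = 2.40, k = 2.00 × 10⁻⁴ min⁻¹)
    L → D (k = 8.90 × 10⁻⁴ min⁻¹)
    G → L (k = 3.70 × 10⁻⁴ min⁻¹)
    G → Q (k = 7.70 × 10⁻⁴ min⁻¹)
    J ⇌ G (K = 1.00, k = 0.00140 min⁻¹)
    E ⇌ J, rate k6*(cs6 - [J]) while solid is left; crystals form when [J] > cs6 (solubility = 1.10 mM, k = 0.0100 min⁻¹)

While solid stood, J refilled from E with a half-life of 0.0481 d, shorter than the half-life of J by the making of G alone, forward step only, of 0.34 d in alder. Larch held J at 5.75% at 3.00 d and at 5.75% at 6.00 d. The bite left larch 62.0% of its E, and larch held 61.7%. For the flask charged with 0.013 M the bite left 47.4%, and that flask held 47.0% of E, with 11.4% of D.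

All runs were generated by integration for an exercise; scatter was added.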